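All runs are calculated on assumed constants, and the scatter is random.

Watch the fraction of starting material left at each reading, not just the target, when you repeat Friday's flask, in which starting material meets partner under a precatalyst to give target and by-product.

| flask | starting material | partner | precatalyst | remark | time |
|---|---|---|---|---|---|
| Friday's | 22 mM | 1.3 equiv | 2 mol% | the very flask that is asked about, followed so far |  |
| Monday's | 22 mM | 0.87 equiv | 2 mol% | run made earlier |  |
| flask | 22 mM | 1.30 equiv | 2 mol% |  | 8.0 d |

| run | time / d | target / % | starting material / % |
|---|---|---|---|
| Friday's | 0.625 | 1 | 97 |
| Friday's | 1.25 | 6 | 91 |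
| Friday's | 2.08 | 13 | 84 |
| Friday's | 3.00 | 16 | 83 |
| Friday's | 4.00 | 19 | 76 |
| Friday's | 5.00 | 24 | 71 |
| Monday's | 0.208 | 0 | 100 |
| Monday's | 0.333 | 1 | 99 |
| Monday's | 0.500 | 1 | 98 |
| Monday's | 0.625 | 1 | 98 |
| Monday's | 1.04 | 3 | 96 |
| Monday's | 1.67 | 7 | 89 |
| Monday's | 2.50 | 11 | 89 |

(readings scatter by 1.5 percentage points)

- target, in percent of the starting material first charged, at 8.0 d
- what to do for the largest gain in target; "none" if nothing gains more than 2 percentage points (south-west / west / north-east / south / none)
- target present, in percent of the starting material first charged, after south-west
- target present, in percent of the starting material first charged, after north-east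

- south-west: change nothing and wait 2.5 d more
- west: at 8.0 d take out 90% of the by-product then present, then wait 2.5 d
- north-east: at 8.0 d add partner, 50.0% of the amount charged, then wait 2.5 d
- south: at 8.0 d add precatalyst, 50.0% of the amount charged, then wait 2.5 d

- the volume of additions can be left aside
- the earlier runs were read with a standard deviation of 1.5 percentage points

1. Before the run reached 8.0 d, I had to decide whether to charge more of anything, so I took Friday's last reading, 71% left at 5.00 d, and got 0.0685 d⁻¹, the leaving constant, which is the natural logarithm of charged over left, divided by the time; it is an apparent pseudo-first-order constant, and it is a reading with a scatter of 1.5 points in the percentage behind it.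

2. Monday's last reading gave 0.0466 d⁻¹, so the ratio of the two constants was 0.680, beside a ratio of partner charges of 0.669, but those two readings stand at different times and carry their scatter, so I took this as a hint that the leaving constant follows partner.

3. Carried to 8.0 d, Friday's constant left me 57.8% of the starting material, and this was my own reckoning, but the loss may not be all target: at 5.00 d Friday's readings left a gap of 5 points, after 1 point at 3.00 d, each gap carrying the scatter of its readings. So I decided to add nothing until both species had been read at 8.0 d.

4. The forecast gave 33% target at 8.0 d, then 39.5% after south-west and 43.5% after north-east, its choice, holding that “there is no clear sign of by-product inhibition or catalyst death”.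

5. The flask gave 21.4%, 20.1% after south-west and 22.9% after north-east, and the move to choose was west, taking out by-product, which gained 5.2 points, against 1.5 points for north-east and 0.74 points for south.

    starting material + catalyst intermediate A ⇌ catalyst intermediate B (K = 810 M⁻¹, k = 1.40 M⁻¹ min⁻¹)
    partner + free catalyst ⇌ catalyst intermediate A (K = 4.40 M⁻¹, k = 1.30 M⁻¹ min⁻¹)
    precatalyst → free catalyst (k = 0.00290 min⁻¹)
    catalyst intermediate D → free catalyst + target (k = 0.230 min⁻¹)
    catalyst intermediate C ⇌ by-product + catalyst intermediate D (K = 0.200 M, k = 1.40 min⁻¹)
    catalyst intermediate B → catalyst intermediate C (k = 0.0420 min⁻¹)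
    target + by-product → side product (k = 0.0270 M⁻¹ min⁻¹)

Friday's flask held 58% of its starting material at 8.0 d, a leaving constant of 0.0681 d⁻¹, with 21.4% target beside 20.5% side product. At 3.32 d in Friday's flask, target was made 2.19 times faster than it was used up, each step taken net. The neighbour of Friday's flask charged with 8 mol% precatalyst had a leaving constant of 0.204 d⁻¹, and at 8.0 d it held 24.3% target and 56.1% side product.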